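Its constants are assumed, and the outcome is calculated.

The vessels differ, one closed, two dosed and one a continuous tank, but each takes the same charge and the same steps.

the same everywhere: initiator 2.0 mM
- Friday's: substrate 20 mM; reagent 19.0 mM (fed, over 8.00 min); time 8.0 min; all but reagent at the start; reagent goes in evenly over 8.00 min, the run ends at 8.0 min
- Sunday's: substrate 20 mM; reagent 19.0 mM; time 8.0 min; a closed flask charged with all of it at once and left for 8.0 min
- Saturday's: substrate 20 mM (fed, over 8.00 min); reagent 19.0 mM; time 8.0 min; a stirred flask in which substrate is dosed at a steady rate over 8.00 min without added volume, worked up at 8.0 min
- Tuesday's: substrate 20 mM; reagent 19.0 mM; a single well-mixed tank run continuously and read at steady state, 8.0 min in it on average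

    reagent + first chain carrier → target + second chain carrier (k1 = 93000 /M/s)
    2 second chain carrier → ended chains (k2 = 2 × 10⁸ /M/s)
    initiator → 2 initiating radical (k3 = 0.0019 /s)
    substrate + initiating radical → capped initiator + first chain carrier (k4 = 3.1 × 10⁶ /M/s)
    substrate + second chain carrier → by-product + first chain carrier (k5 = 8.2 × 10⁶ /M/s)

- where a step has two of a species, its rate is k times that concentration squared, and two are used at each turn
- the stated concentrations are those of everything mixed, before any reaction; amounts are the same in each set-up
- the feed brings no volume worth counting
- run time (Friday's): 8.0 min

* the set-up with the highest amount of target at the outlet or at the end, in percent of the substrate put in ("none" if the first two lie within 2 percentage points) (Friday's / Sunday's / Saturday's / Tuesday's / none)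
* amount of target at the outlet or at the end, in percent of the substrate put in, Friday's
* amount of target at the outlet or at the end, in percent of the substrate put in, Sunday's
* amount of target at the outlet or at the end, in percent of the substrate put in, Saturday's
* amount of target at the outlet or at the end, in percent of the substrate put in, Tuesday's

Target comes from one step, reagent meeting first chain carrier, at one reagent per target. Reagent charge over substrate charge, 95.0%, is therefore the ceiling on the percent asked for, and reagent, at 19.0 mM against 20 mM of substrate, is the limiting reagent.

Which numbers have to be known well? Both charges pass straight into the ceiling while reagent is the shorter of the two, so those two have to be known well. The constants enter through a different question: whether the chain turns reagent over within the time given. In Sunday's flask, first chain carrier builds up from the initiator while reagent falls against it. An estimate of the time for this, with the ended-chains step left out, is one over the root of the product of the target step's constant, the initiator step's constant and the initiator charge, which is 1.68 s. That is 286 times shorter than the 8.0 min allowed, and the two constants in it sit under a root, so a rough knowledge of those two serves. The dosing time of 8.00 min and the average stay of 8.0 min in Tuesday's tank are as long against it, so this reckoning takes each dose, and what enters the tank, as turned over soon after it arrives. It commits to 95.0% for Friday's, 95.0% for Sunday's, 95.0% for Saturday's and 95.0% for Tuesday's, with no winner beyond the margin of 2 percentage points.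

The forecast gives 95% for Friday's, 95% for Sunday's, 95% for Saturday's and 95% for Tuesday's, and none as best, on the ground that “reagent is consumed essentially completely in every set-up”.

The flasks give 95.0% for Friday's, 95.0% for Sunday's, 95.0% for Saturday's and 95.0% for Tuesday's, so the best is none. Sunday's flask ends with 5.00% of the substrate charged standing as first chain carrier, the same size as the 5.00% gap above the ceiling. With less reagent in Saturday's flask, the ceiling at 18.0 mM reads 90.0%, and that is the nearest reagent amount at which Saturday's answer has moved by 5 points.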